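**Retrosynthetic overview**
1. Target ⇐ silyl-protected 8-epi alcohol 27: the angelate is put on with inversion at C8 (Mitsunobu), then both silyl ethers are removed.
2. Key disconnection C7–C8: the ten-membered ring (second ring) is closed by an intramolecular CrCl2 Barbier allylation. C7, the β-carbon of the lactone carbonyl of a 3-(bromomethyl)butenolide (homoenolate, d3 reactivity), attacks the C8 aldehyde; this sets C7 and C8 and unveils the α-methylene lactone.
3. The butenolide (first ring) comes from ring-closing metathesis of the C6 2-(bromomethyl)acrylate ester.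
4. C2–C3: a catalytic asymmetric alkenylzinc addition joins a west alkyne (C8–C10, C1, C2; from Sharpless epoxidation of (E)-3-methylpent-2-en-4-yn-1-ol) to an east Z-enal (C3–C7; from crotonaldehyde, propyne and DMF).

Assumption: C-numbers in the text follow germacranolide numbering (C1–C10 ring, C11–C13 lactone, C14/C15 methyls); the facial sense of the ProPhenol and MIB catalysts is taken from their usual models and the ligand antipode is used if a model run shows the opposite.

Step 1
Reactants: 1 (E)-3-methylpent-2-en-4-yn-1-ol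
Product: 2 [(2S,3S)-3-ethynyl-3-methyloxiran-2-yl]methanol
Conditions: Ti(OiPr)4 (10 mol %), L-(+)-diethyl tartrate (12 mol %), t-BuOOH, 4 Å MS, CH2Cl2, −20 °C
Reagents that add atoms: tert-butyl hydroperoxide, CC(C)(C)OO
Why: Sharpless asymmetric epoxidation of the allylic alcohol; the L-(+)-tartrate catalyst delivers oxygen to the same face as in geraniol and gives the (2S,3S)-epoxide, which fixes the future C10 carbinol.

Step 2
Reactants: 2 [(2S,3S)-3-ethynyl-3-methyloxiran-2-yl]methanol
Product: 3 (3R)-3-methylpent-4-yne-1,3-diol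
Conditions: NaAlH2(OCH2CH2OCH3)2, THF, 0 °C; aq potassium sodium tartrate
Reagents that add atoms: none
Why: Hydroxyl-directed reductive opening of a 2,3-epoxy alcohol, in which the C1 alkoxyaluminate delivers hydride to C2 so that the 1,3-diol forms and the tertiary C–O stereocentre is untouched, the terminal alkyne being deprotonated and therefore spared.

Step 3
Reactants: 3 (3R)-3-methylpent-4-yne-1,3-diol
Product: 4 (3R)-3-methyl-3,5-bis(triethylsilyloxy)pent-1-yne
Conditions: Et3SiOTf (2.4 equiv), 2,6-lutidine, CH2Cl2, −78 → 0 °C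
Reagents that add atoms: triethylsilyl trifluoromethanesulfonate, CC[Si](CC)(CC)OS(=O)(=O)C(F)(F)F
Why: Silyl triflate silylation caps the primary and the tertiary hydroxyl so that the alkyne can be hydroborated later; no stereocentre is touched.

Step 4
Reactants: 5 (E)-but-2-enal (crotonaldehyde); 6 propyne
Product: 8 (2E,4S)-hept-2-en-5-yn-4-ol, via methyl(prop-1-ynyl)zinc 7 (not isolated)
Conditions: Me2Zn (3 equiv), (R,R)-ProPhenol (10 mol %), Ph3P=O (20 mol %), toluene, 0 → 4 °C; aq NH4Cl
Reagents that add atoms: none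
Why: Catalytic asymmetric alkynylation of an enal with the dinuclear zinc–ProPhenol catalyst; the ligand shields one aldehyde face so that 1,2-addition of the propynyl group gives the (4S)-carbinol, the future C6.

Step 5
Reactants: 8 (2E,4S)-hept-2-en-5-yn-4-ol
Product: 10 (2Z,4S,5E)-2-iodohepta-2,5-dien-4-ol, via cyclic alkenylalanate 9 (not isolated)
Conditions: NaAlH2(OCH2CH2OCH3)2, THF, 0 °C → rt; EtOAc; I2, −78 → 0 °C
Reagents that add atoms: iodine, [I][I]
Why: Hydroxyl-directed trans-hydroalumination of the propargylic alcohol and iodinolysis with retention put iodine on the distal carbon cis to the carbinol, which sets the Z geometry of the future C4=C5 bond while the carbinol centre is untouched.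

Step 6
Reactants: 10 (2Z,4S,5E)-2-iodohepta-2,5-dien-4-ol; 11 N,N-dimethylformamide
Product: 15 (2Z,4S,5E)-2-methyl-4-(triethylsilyloxy)hepta-2,5-dienal, via dilithio alkoxide–alkenyllithium 12 (not isolated), via lithium hemiaminal alkoxide 13 (not isolated), via bis(triethylsilyl) hemiaminal 14 (not isolated)
Conditions: MeLi (1.05 equiv), then t-BuLi (2.1 equiv), Et2O, −78 °C; DMF; Et3SiCl (2.5 equiv), −78 → 0 °C; pH 7 buffer
Reagents that add atoms: chlorotriethylsilane, CC[Si](Cl)(CC)CC
Why: Iodine–lithium exchange with retention of olefin geometry and Bouveault-type formylation with DMF give the Z-enal; the alkoxide carries no silyl group during the exchange (no retro-Brook shift) and is silylated in the same flask so that the γ-hydroxy enal cannot close to a lactol, and no stereocentre is made.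

Step 7
Reactants: 4 (3R)-3-methyl-3,5-bis(triethylsilyloxy)pent-1-yne; 15 (2Z,4S,5E)-2-methyl-4-(triethylsilyloxy)hepta-2,5-dienal
Product: 18 (2E,4S,5Z,7R,8E,10R)-6,10-dimethyl-4,10,12-tris(triethylsilyloxy)dodeca-2,5,8-trien-7-ol, via alkenyldicyclohexylborane 16 (not isolated), via alkenyl(methyl)zinc 17 (not isolated)
Conditions: 4, Cy2BH, toluene, 0 °C → rt; Me2Zn, −78 °C; (+)-3-exo-morpholinoisoborneol [(+)-MIB, 5 mol %]; 15, −20 → 0 °C; aq NH4Cl
Reagents that add atoms: none
Why: Oppolzer-type sequence of syn hydroboration (E-alkene C1=C2), boron-to-zinc transmetalation and amino-alcohol-catalysed alkenylzinc addition; (+)-MIB directs the alkenyl group to the Re face of the enal and sets the new carbinol (C3 of the target, 7R in 18) under catalyst control.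

Step 8
Reactants: 18 (2E,4S,5Z,7R,8E,10R)-6,10-dimethyl-4,10,12-tris(triethylsilyloxy)dodeca-2,5,8-trien-7-ol
Product: 19 (2E,4S,5Z,7R,8E,10R)-7-(tert-butyldimethylsilyloxy)-6,10-dimethyl-4,10,12-tris(triethylsilyloxy)dodeca-2,5,8-triene
Conditions: t-BuMe2SiOTf (1.3 equiv), 2,6-lutidine, CH2Cl2, −78 °C
Reagents that add atoms: tert-butyldimethylsilyl trifluoromethanesulfonate, CC(C)(C)[Si](C)(C)OS(=O)(=O)C(F)(F)F
Why: Silyl triflate silylation puts the most robust silyl group of the molecule on the bis-allylic C3 hydroxyl; stereocentres are untouched.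

Step 9
Reactants: 19 (2E,4S,5Z,7R,8E,10R)-7-(tert-butyldimethylsilyloxy)-6,10-dimethyl-4,10,12-tris(triethylsilyloxy)dodeca-2,5,8-triene
Product: 20 (3R,4E,6R,7Z,9S,10E)-6-(tert-butyldimethylsilyloxy)-3,7-dimethyl-3-(triethylsilyloxy)dodeca-4,7,10-triene-1,9-diol
Conditions: pyridinium p-toluenesulfonate (0.2 equiv), MeOH–CH2Cl2 1:1, 0 °C
Reagents that add atoms: none
Why: Selective acid-catalysed methanolysis, which removes the primary (C8) and secondary (C6) triethylsilyl ethers much faster than the hindered tertiary triethylsilyl ether at C10 and the TBS ether at C3.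

Step 10
Reactants: 20 (3R,4E,6R,7Z,9S,10E)-6-(tert-butyldimethylsilyloxy)-3,7-dimethyl-3-(triethylsilyloxy)dodeca-4,7,10-triene-1,9-diol
Product: 21 (3R,4E,6R,7Z,9S,10E)-6-(tert-butyldimethylsilyloxy)-9-hydroxy-3,7-dimethyl-3-(triethylsilyloxy)dodeca-4,7,10-trienal
Conditions: TEMPO (10 mol %), PhI(OAc)2 (1.1 equiv), CH2Cl2, rt
Reagents that add atoms: none
Why: Oxoammonium (TEMPO/PhI(OAc)2) oxidation is selective for the unhindered primary alcohol over the hindered secondary bis-allylic one and stops at the C8 aldehyde.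

Step 11
Reactants: 21 (3R,4E,6R,7Z,9S,10E)-6-(tert-butyldimethylsilyloxy)-9-hydroxy-3,7-dimethyl-3-(triethylsilyloxy)dodeca-4,7,10-trienal; 22 2-(bromomethyl)prop-2-enoic acid
Product: 24 (2E,4S,5Z,7R,8E,10R)-7-(tert-butyldimethylsilyloxy)-6,10-dimethyl-12-oxo-10-(triethylsilyloxy)dodeca-2,5,8-trien-4-yl 2-(bromomethyl)prop-2-enoate, via O-acylisourea 23 (not isolated)
Conditions: N,N'-diisopropylcarbodiimide (1.5 equiv), DMAP (5 mol %), CH2Cl2, −20 → 0 °C
Reagents that add atoms: none
Why: Steglich-type carbodiimide esterification acylates the only free hydroxyl (C6) under near-neutral conditions that leave the allylic bromide and the β-silyloxy aldehyde intact, with retention at C6.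

Step 12
Reactants: 24 (2E,4S,5Z,7R,8E,10R)-7-(tert-butyldimethylsilyloxy)-6,10-dimethyl-12-oxo-10-(triethylsilyloxy)dodeca-2,5,8-trien-4-yl 2-(bromomethyl)prop-2-enoate
Product: 25 (3R,4E,6R,7Z)-8-[(2R)-4-(bromomethyl)-5-oxo-2,5-dihydrofuran-2-yl]-6-(tert-butyldimethylsilyloxy)-3,7-dimethyl-3-(triethylsilyloxy)octa-4,7-dienal
Conditions: second-generation Grubbs catalyst (H2IMes)(PCy3)Cl2Ru=CHPh (10 mol %), toluene (5 mM), 60 °C, argon sparge
Reagents that add atoms: none
Why: Ring-closing metathesis between the propenyl group and the acrylate forms the butenolide with loss of propene; the C1=C2 olefin (flanked by a quaternary and a silyloxy-bearing carbon) and the trisubstituted C4=C5 olefin are too hindered to compete.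

Step 13
Reactants: 25 (3R,4E,6R,7Z)-8-[(2R)-4-(bromomethyl)-5-oxo-2,5-dihydrofuran-2-yl]-6-(tert-butyldimethylsilyloxy)-3,7-dimethyl-3-(triethylsilyloxy)octa-4,7-dienal
Product: 27 (3aR,4S,6R,7E,9R,10Z,11aR)-9-(tert-butyldimethylsilyloxy)-4-hydroxy-6,10-dimethyl-3-methylidene-6-(triethylsilyloxy)-3a,4,5,6,9,11a-hexahydrocyclodeca[b]furan-2(3H)-one, via allylchromium dichloride species 26 (not isolated)
Conditions: CrCl2 (8 equiv), THF, rt, 25 added by syringe pump over 10 h (final 2 mM); aq NH4Cl
Reagents that add atoms: none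
Why: Proposed new method: intramolecular Nozaki–Hiyama-type (Barbier) allylation in which divalent chromium turns the allylic bromide into an allylchromium species whose γ-carbon C7 (the β-carbon of the lactone carbonyl, a homoenolate nucleophile) attacks the C8 aldehyde through a closed chair transition state; attack anti to the C5 substituent gives the trans-fused lactone (C7 R), the ring-locked E-type allyl geometry with the tether equatorial gives the 7,8-anti alcohol (C8 S, to be inverted in step 14) and the exo-methylene lactone emerges directly; the closest known reactions are CrCl2-mediated ten-membered ring closures of 2-(alkoxycarbonyl)allyl bromides onto aldehydes and intermolecular Barbier reactions of 3-(bromomethyl)butenolides, which give this same anti, trans sense.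

Step 14
Reactants: 27 (3aR,4S,6R,7E,9R,10Z,11aR)-9-(tert-butyldimethylsilyloxy)-4-hydroxy-6,10-dimethyl-3-methylidene-6-(triethylsilyloxy)-3a,4,5,6,9,11a-hexahydrocyclodeca[b]furan-2(3H)-one; 28 angelic acid [(2Z)-2-methylbut-2-enoic acid]
Product: 30 (3aR,4R,6R,7E,9R,10Z,11aR)-9-(tert-butyldimethylsilyloxy)-6,10-dimethyl-3-methylidene-2-oxo-6-(triethylsilyloxy)-2,3,3a,4,5,6,9,11a-octahydrocyclodeca[b]furan-4-yl (2Z)-2-methylbut-2-enoate, via alkoxyphosphonium angelate 29 (not isolated)
Conditions: PPh3 (3 equiv) and DIAD (3 equiv) premixed, toluene, 0 °C; then 27 and 28 (3 equiv), 0 °C → rt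
Reagents that add atoms: none
Why: Mitsunobu esterification, in which SN2 displacement of the alkoxyphosphonium by angelate inverts C8 to the required configuration (8R, position 4 of 30) and, because the acid is never activated as an acyl electrophile, the Z geometry of the angelate is kept.

Step 15
Reactants: 30 (3aR,4R,6R,7E,9R,10Z,11aR)-9-(tert-butyldimethylsilyloxy)-6,10-dimethyl-3-methylidene-2-oxo-6-(triethylsilyloxy)-2,3,3a,4,5,6,9,11a-octahydrocyclodeca[b]furan-4-yl (2Z)-2-methylbut-2-enoate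
Product: 31 (3aR,4R,6R,7E,9R,10Z,11aR)-6,9-dihydroxy-6,10-dimethyl-3-methylidene-2-oxo-2,3,3a,4,5,6,9,11a-octahydrocyclodeca[b]furan-4-yl (2Z)-2-methylbut-2-enoate (CNP0262559.4)
Conditions: HF·pyridine, pyridine, THF, 0 °C → rt
Reagents that add atoms: none
Why: Fluoride-mediated desilylation removes the TBS ether at C3 and the triethylsilyl ether at C10 without touching the angelate, the α-methylene lactone or any stereocentre.

**Compound list**
1 | (E)-3-methylpent-2-en-4-yn-1-ol | C#C/C(C)=C/CO | starting material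
2 | [(2S,3S)-3-ethynyl-3-methyloxiran-2-yl]methanol | C#C[C@]1(C)O[C@H]1CO | intermediate
3 | (3R)-3-methylpent-4-yne-1,3-diol | C#C[C@](C)(O)CCO | intermediate
4 | (3R)-3-methyl-3,5-bis(triethylsilyloxy)pent-1-yne | C#C[C@](C)(O[Si](CC)(CC)CC)CCO[Si](CC)(CC)CC | intermediate
5 | (E)-but-2-enal (crotonaldehyde) | C/C=C/C=O | starting material
6 | propyne | CC#C | starting material
7 | methyl(prop-1-ynyl)zinc (not isolated) | CC#C[Zn]C | intermediate
8 | (2E,4S)-hept-2-en-5-yn-4-ol | C/C=C/[C@H](O)C#CC | intermediate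
9 | cyclic alkenylalanate, sodium salt, from 8 (not isolated) | C/C=C/[C@@H]1O[Al-](OCCOC)(OCCOC)C(C)=C1.[Na+] | intermediate
10 | (2Z,4S,5E)-2-iodohepta-2,5-dien-4-ol | C/C=C/[C@H](O)/C=C(/C)I | intermediate
11 | N,N-dimethylformamide | CN(C)C=O | starting material
12 | lithium (2E,4S,5E)-2-lithiohepta-2,5-dien-4-olate (not isolated) | C/C=C/[C@H](O[Li])/C=C(/C)[Li] | intermediate
13 | dilithium hemiaminal alkoxide from 12 and DMF (not isolated) | C/C=C/[C@H](O[Li])/C=C(/C)C(O[Li])N(C)C | intermediate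
14 | (2Z,4S,5E)-N,N,2-trimethyl-1,4-bis(triethylsilyloxy)hepta-2,5-dien-1-amine (not isolated) | C/C=C/[C@H](O[Si](CC)(CC)CC)/C=C(/C)C(O[Si](CC)(CC)CC)N(C)C | intermediate
15 | (2Z,4S,5E)-2-methyl-4-(triethylsilyloxy)hepta-2,5-dienal | C/C=C/[C@H](O[Si](CC)(CC)CC)/C=C(/C)C=O | intermediate
16 | dicyclohexyl[(1E,3R)-3-methyl-3,5-bis(triethylsilyloxy)pent-1-enyl]borane (not isolated) | C1CCCCC1B(C1CCCCC1)/C=C/[C@](C)(O[Si](CC)(CC)CC)CCO[Si](CC)(CC)CC | intermediate
17 | methyl[(1E,3R)-3-methyl-3,5-bis(triethylsilyloxy)pent-1-enyl]zinc (not isolated) | C[Zn]/C=C/[C@](C)(O[Si](CC)(CC)CC)CCO[Si](CC)(CC)CC | intermediate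
18 | (2E,4S,5Z,7R,8E,10R)-6,10-dimethyl-4,10,12-tris(triethylsilyloxy)dodeca-2,5,8-trien-7-ol | C/C=C/[C@H](O[Si](CC)(CC)CC)/C=C(/C)[C@H](O)/C=C/[C@](C)(O[Si](CC)(CC)CC)CCO[Si](CC)(CC)CC | intermediate
19 | (2E,4S,5Z,7R,8E,10R)-7-(tert-butyldimethylsilyloxy)-6,10-dimethyl-4,10,12-tris(triethylsilyloxy)dodeca-2,5,8-triene | C/C=C/[C@H](O[Si](CC)(CC)CC)/C=C(/C)[C@H](O[Si](C)(C)C(C)(C)C)/C=C/[C@](C)(O[Si](CC)(CC)CC)CCO[Si](CC)(CC)CC | intermediate
20 | (3R,4E,6R,7Z,9S,10E)-6-(tert-butyldimethylsilyloxy)-3,7-dimethyl-3-(triethylsilyloxy)dodeca-4,7,10-triene-1,9-diol | C/C=C/[C@H](O)/C=C(/C)[C@H](O[Si](C)(C)C(C)(C)C)/C=C/[C@](C)(O[Si](CC)(CC)CC)CCO | intermediate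
21 | (3R,4E,6R,7Z,9S,10E)-6-(tert-butyldimethylsilyloxy)-9-hydroxy-3,7-dimethyl-3-(triethylsilyloxy)dodeca-4,7,10-trienal | C/C=C/[C@H](O)/C=C(/C)[C@H](O[Si](C)(C)C(C)(C)C)/C=C/[C@](C)(O[Si](CC)(CC)CC)CC=O | intermediate
22 | 2-(bromomethyl)prop-2-enoic acid | C=C(CBr)C(=O)O | starting material
23 | O-acylisourea from 22 and diisopropylcarbodiimide (not isolated) | C=C(CBr)C(=O)OC(=NC(C)C)NC(C)C | intermediate
24 | (2E,4S,5Z,7R,8E,10R)-7-(tert-butyldimethylsilyloxy)-6,10-dimethyl-12-oxo-10-(triethylsilyloxy)dodeca-2,5,8-trien-4-yl 2-(bromomethyl)prop-2-enoate | C/C=C/[C@H](OC(=O)C(=C)CBr)/C=C(/C)[C@H](O[Si](C)(C)C(C)(C)C)/C=C/[C@](C)(O[Si](CC)(CC)CC)CC=O | intermediate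
25 | (3R,4E,6R,7Z)-8-[(2R)-4-(bromomethyl)-5-oxo-2,5-dihydrofuran-2-yl]-6-(tert-butyldimethylsilyloxy)-3,7-dimethyl-3-(triethylsilyloxy)octa-4,7-dienal | BrCC1=C[C@H](OC1=O)/C=C(/C)[C@H](O[Si](C)(C)C(C)(C)C)/C=C/[C@](C)(O[Si](CC)(CC)CC)CC=O | intermediate
26 | allylchromium dichloride species from 25 (Br replaced by CrCl2; not isolated) | Cl[Cr](Cl)CC1=C[C@H](OC1=O)/C=C(/C)[C@H](O[Si](C)(C)C(C)(C)C)/C=C/[C@](C)(O[Si](CC)(CC)CC)CC=O | intermediate
27 | (3aR,4S,6R,7E,9R,10Z,11aR)-9-(tert-butyldimethylsilyloxy)-4-hydroxy-6,10-dimethyl-3-methylidene-6-(triethylsilyloxy)-3a,4,5,6,9,11a-hexahydrocyclodeca[b]furan-2(3H)-one | C=C1C(=O)O[C@@H]2/C=C(/C)[C@H](O[Si](C)(C)C(C)(C)C)/C=C/[C@](C)(O[Si](CC)(CC)CC)C[C@H](O)[C@@H]12 | intermediate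
28 | angelic acid, (2Z)-2-methylbut-2-enoic acid | C/C=C(/C)C(=O)O | starting material
29 | alkoxyphosphonium angelate of 27 (C8–O–PPh3 cation, angelate anion; not isolated) | C=C1C(=O)O[C@@H]2/C=C(/C)[C@H](O[Si](C)(C)C(C)(C)C)/C=C/[C@](C)(O[Si](CC)(CC)CC)C[C@H](O[P+](c3ccccc3)(c3ccccc3)c3ccccc3)[C@@H]12.C/C=C(/C)C(=O)[O-] | intermediate
30 | (3aR,4R,6R,7E,9R,10Z,11aR)-9-(tert-butyldimethylsilyloxy)-6,10-dimethyl-3-methylidene-2-oxo-6-(triethylsilyloxy)-2,3,3a,4,5,6,9,11a-octahydrocyclodeca[b]furan-4-yl (2Z)-2-methylbut-2-enoate | C=C1C(=O)O[C@@H]2/C=C(/C)[C@H](O[Si](C)(C)C(C)(C)C)/C=C/[C@](C)(O[Si](CC)(CC)CC)C[C@@H](OC(=O)/C(C)=C\C)[C@@H]12 | intermediate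
31 | (3aR,4R,6R,7E,9R,10Z,11aR)-6,9-dihydroxy-6,10-dimethyl-3-methylidene-2-oxo-2,3,3a,4,5,6,9,11a-octahydrocyclodeca[b]furan-4-yl (2Z)-2-methylbut-2-enoate (CNP0262559.4) | C=C1C(=O)O[C@@H]2/C=C(/C)[C@H](O)/C=C/[C@](C)(O)C[C@@H](OC(=O)/C(C)=C\C)[C@@H]12 | target

**Step count and risks**

Total step count: 15. Longest linear sequence: 12 steps (steps 4–15, from crotonaldehyde); the west fragment (steps 1–3) joins at step 7.

The three steps most likely to fail:

Step 13 (ring closure). A ten-membered ring is closed by an organochromium species that has not been used in this exact setting; oligomerisation, β-elimination of the lactone carboxylate from the allylmetal, or a cis-fused or 8-epimeric product are possible. The fallback sets out from bromide 25: copper-catalysed borylation (B2pin2, CuCl 10 mol %, KOAc, DMF, 0 °C) gives the pinacol allylboronate F1, a metal-free isolable allyl donor. Heated in dilute toluene (2 mM, 60–80 °C, Sc(OTf)3 10 mol % if needed), F1 closes the ring by intramolecular allylboration through the same closed chair transition state (same trans, anti sense); aqueous work-up cleaves the borate and the route is rejoined at alcohol 27.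

Step 14 (Mitsunobu inversion with angelic acid). The C8 carbinol is hindered by the ring fusion and the neighbouring quaternary C10, so elimination or retention through an acyloxyphosphonium path can compete, and PPh3 may add to the α-methylene lactone. The fallback sets out from alcohol 27: sulfonylation (ClCH2SO2Cl, pyridine, CH2Cl2, 0 °C) gives the chloromethanesulfonate F2 with C8 unchanged. F2 is displaced with inversion by cesium angelate (made in the flask from 28 and Cs2CO3; 18-crown-6, toluene, 60 °C), and the route is rejoined at ester 30.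

Step 7 (asymmetric alkenylzinc union). A neopentyl-type alkenylzinc and a Z-configured γ-silyloxy enal are combined; loss of the Z geometry under zinc Lewis acidity or weak facial control would damage C3. The fallback sets out from alkyne 4 and enal 15. Me2Zn with (R,R)-ProPhenol (10 mol %, Ph3P=O, toluene, 4 °C) converts 4 into the methyl(alkynyl)zinc species F3, which adds to 15 under ligand control to give the propargylic alcohol F4 (same spatial arrangement at C3 as in 18). Hydroxyl-directed trans-hydroalumination with NaAlH2(OCH2CH2OCH3)2 (THF, 0 °C → rt) then proceeds through the cyclic alkenylalanate F5, and protonolysis gives the E-olefin, rejoining the route at alcohol 18.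

Further compounds
F1 | step 13 | pinacol allylboronate: 25 with Br replaced by 4,4,5,5-tetramethyl-1,3,2-dioxaborolan-2-yl (all stereocentres as in 25) | CC1(C)OB(CC2=C[C@H](OC2=O)/C=C(/C)[C@H](O[Si](C)(C)C(C)(C)C)/C=C/[C@](C)(O[Si](CC)(CC)CC)CC=O)OC1(C)C
F2 | step 14 | chloromethanesulfonate ester of alcohol 27 (configuration at every centre as in 27) | C=C1C(=O)O[C@@H]2/C=C(/C)[C@H](O[Si](C)(C)C(C)(C)C)/C=C/[C@](C)(O[Si](CC)(CC)CC)C[C@H](OS(=O)(=O)CCl)[C@@H]12
F3 | step 7 | methyl[(3R)-3-methyl-3,5-bis(triethylsilyloxy)pent-1-ynyl]zinc | C[Zn]C#C[C@](C)(O[Si](CC)(CC)CC)CCO[Si](CC)(CC)CC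
F4 | step 7 | (2E,4S,5Z,7S,10R)-6,10-dimethyl-4,10,12-tris(triethylsilyloxy)dodeca-2,5-dien-8-yn-7-ol (descriptor 7S only because the alkynyl branch outranks the alkenyl branch) | C/C=C/[C@H](O[Si](CC)(CC)CC)/C=C(/C)[C@H](O)C#C[C@](C)(O[Si](CC)(CC)CC)CCO[Si](CC)(CC)CC
F5 | step 7 | cyclic alkenylalanate, sodium salt, from F4 (Al on C1 and on the C3 oxygen) | C/C=C/[C@H](O[Si](CC)(CC)CC)/C=C(/C)[C@@H]1O[Al-](OCCOC)(OCCOC)C(=C1)[C@](C)(O[Si](CC)(CC)CC)CCO[Si](CC)(CC)CC.[Na+]
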